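**Plan**

- Ring labels: ring A is the 1,4-dioxygenated ring, ring B the 1,2-dioxygenated ring, ring C the para-linked ring, ring D the meta-linked ring.
- Enabling feature: the ring B carbon para to the hydroxyl-bearing carbon carries the two-carbon bridge to ring A. At the stilbene oxidation level this is an aryl–vinyl bond, which an iodide at that ring B carbon and a vinyl group on ring A (ortho to the ring A ether oxygen) can form.
- Retrosynthesis: cut the two O–CH3 bonds and return the A/B bridge to a stilbene, then cut the ring B carbon to bridge carbon bond. The seco compound is cut further at the vinyl C=C, the ring A C–O ether bond, the C/D bridge C–C bond and the ring C C–O ether bond.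
- Forward: B–O–C ether by SNAr, C/D bibenzyl by Wittig olefination and diimide reduction, D–O–A ether by SNAr, methylenation, Heck closure of the 18-membered ring, hydrogenation, demethylation.
- Stereochemistry: the target has no stereocentre. The E-alkene formed on ring closure is removed by hydrogenation.

Key step: step 7

Remark: the Wittig olefination in step 3 should give an E/Z mixture. Compound 7 is therefore written without alkene geometry, and both isomers converge on 8 in step 4.

**Route**

Step 1
Reactants: 1 5-iodo-2-methoxyphenol; 2 4-fluorobenzaldehyde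
Product: 3 4-(5-iodo-2-methoxyphenoxy)benzaldehyde
Conditions: K2CO3, DMF, 120 °C
Reagents that add atoms: none
Why: Nucleophilic aromatic substitution (SNAr), in which phenol 1, deprotonated by K2CO3, displaces the fluoride para to the activating formyl group while the aryl iodide stays inert because no transition metal is present.

Step 2
Reactants: 4 3-hydroxybenzyl alcohol
Product: 5 (3-hydroxybenzyl)triphenylphosphonium bromide
Conditions: PPh3·HBr, MeCN, reflux
Reagents that add atoms: triphenylphosphine hydrobromide, Br.P(c1ccccc1)(c1ccccc1)c1ccccc1
Why: Phosphonium salt formation from a benzylic alcohol, in which acid activation of the benzylic hydroxyl allows substitution by triphenylphosphine and leaves the phenol untouched.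

Step 3
Reactants: 3 4-(5-iodo-2-methoxyphenoxy)benzaldehyde; 5 (3-hydroxybenzyl)triphenylphosphonium bromide
Product: 7 3-{2-[4-(5-iodo-2-methoxyphenoxy)phenyl]ethenyl}phenol (E/Z mixture), via ylide phenoxide 6 (not isolated)
Conditions: KOtBu (2 equiv per 5), THF, 0 °C to rt; then dilute aq. HCl
Reagents that add atoms: none
Why: Wittig olefination, in which two equivalents of base convert 5 into the semi-stabilised benzylic ylide 6 (also a phenoxide) that condenses with the aryl aldehyde, the alkene geometry being irrelevant because step 4 saturates it.

Step 4
Reactants: 7 3-{2-[4-(5-iodo-2-methoxyphenoxy)phenyl]ethenyl}phenol (E/Z mixture)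
Product: 8 3-{2-[4-(5-iodo-2-methoxyphenoxy)phenyl]ethyl}phenol
Conditions: TsNHNH2 (excess, in portions), NaOAc, THF/H2O, reflux
Reagents that add atoms: none
Why: Diimide reduction, in which diimide released thermally from tosylhydrazide delivers two hydrogens to either stilbene isomer through a concerted cyclic transition state and, unlike hydrogenation over palladium, does not cleave the aryl iodide.

Step 5
Reactants: 8 3-{2-[4-(5-iodo-2-methoxyphenoxy)phenyl]ethyl}phenol; 9 2-fluoro-5-methoxybenzaldehyde
Product: 10 2-(3-{2-[4-(5-iodo-2-methoxyphenoxy)phenyl]ethyl}phenoxy)-5-methoxybenzaldehyde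
Conditions: K2CO3, DMAc, 150 °C
Reagents that add atoms: none
Why: Nucleophilic aromatic substitution (SNAr), in which the ortho formyl group activates the C–F bond of 9 towards deprotonated phenol 8, the higher temperature offsets the deactivating para methoxy group, and the metal-free conditions spare the iodide.

Step 6
Reactants: 10 2-(3-{2-[4-(5-iodo-2-methoxyphenoxy)phenyl]ethyl}phenoxy)-5-methoxybenzaldehyde
Product: 11 2-ethenyl-1-(3-{2-[4-(5-iodo-2-methoxyphenoxy)phenyl]ethyl}phenoxy)-4-methoxybenzene
Conditions: Ph3PCH3Br, KOtBu, THF, 0 °C to rt
Reagents that add atoms: methyltriphenylphosphonium bromide, C[P+](c1ccccc1)(c1ccccc1)c1ccccc1.[Br-]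
Why: Wittig methylenation, in which the non-stabilised ylide converts the aryl aldehyde into the styrene and does not touch the aryl iodide or the ethers.

Step 7
Reactants: 11 2-ethenyl-1-(3-{2-[4-(5-iodo-2-methoxyphenoxy)phenyl]ethyl}phenoxy)-4-methoxybenzene
Product: 12 macrocyclic E-stilbene dimethyl ether (18-membered ring; ring A and ring B joined by an E-CH=CH bridge, ring B and ring C by oxygen, ring C and ring D by CH2CH2, ring D and ring A by oxygen; methoxy on ring A para to its ether oxygen and on ring B ortho to its ether oxygen)
Conditions: Pd(OAc)2 (20 mol%), P(o-tol)3 (40 mol%), Et3N, MeCN/DMF, 90 °C, slow addition of 11 to about 2 mM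
Reagents that add atoms: none
Why: Zerovalent palladium formed from Pd(OAc)2 and P(o-tol)3 inserts into the ring B C–I bond, the arylpalladium iodide adds syn across the ring A vinyl group with the aryl group going to the terminal carbon, and syn β-hydride elimination followed by transfer of HI to Et3N releases the stilbene and the catalyst. The closest known reaction type is the intramolecular Mizoroki–Heck macrocyclisation of an aryl iodide onto a terminal alkene. The one ring formed is the 18-membered macrocycle, closed in the endo mode because the terminal alkene carbon becomes a ring atom. No stereocentre is created; the E geometry follows from the anti placement of the two aryl groups in the conformer that undergoes β-hydride elimination, and step 8 erases it in any case. The step needs terminal rather than internal arylation, which the steric and electronic bias of a styrene on the neutral Heck pathway provides and which the alternative 17-membered exo ring with a 1,1-diarylethene would further disfavour. It also needs ring closure to outrun oligomerisation, which slow addition at high dilution and the folding allowed by the two diaryl ether hinges and the flexible C/D bridge should secure.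

Step 8
Reactants: 12 macrocyclic E-stilbene dimethyl ether
Product: 13 dihydroptychantol A dimethyl ether (the macrocycle of 12 with the A/B bridge saturated to CH2CH2)
Conditions: H2 (1 atm), 10% Pd/C, EtOAc/MeOH, rt
Reagents that add atoms: none
Why: Heterogeneous catalytic hydrogenation, in which the disubstituted stilbene is saturated while diaryl ethers and methyl ethers are stable and no halogen remains to be lost.

Step 9
Reactants: 13 dihydroptychantol A dimethyl ether
Product: 15 dihydroptychantol A, via bis(dibromoboryl) ether 14 (not isolated)
Conditions: BBr3, CH2Cl2, −78 °C to rt; then H2O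
Reagents that add atoms: none
Why: Lewis acid cleavage of aryl methyl ethers, in which BBr3 coordinates each methoxy oxygen and bromide removes the methyl group by SN2 to give borate 14, whose hydrolysis frees both phenols while the diaryl ether bonds are not attacked.

**Compound list**

1 | 5-iodo-2-methoxyphenol | COc1ccc(I)cc1O | starting material
2 | 4-fluorobenzaldehyde | O=Cc1ccc(F)cc1 | starting material
3 | 4-(5-iodo-2-methoxyphenoxy)benzaldehyde | COc1ccc(I)cc1Oc1ccc(C=O)cc1 | intermediate
4 | 3-hydroxybenzyl alcohol | OCc1cccc(O)c1 | starting material
5 | (3-hydroxybenzyl)triphenylphosphonium bromide | Oc1cccc(C[P+](c2ccccc2)(c2ccccc2)c2ccccc2)c1.[Br-] | intermediate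
6 | potassium 3-[(triphenylphosphoranylidene)methyl]phenolate (ylide phenoxide, not isolated) | [K+].[O-]c1cccc(C=P(c2ccccc2)(c2ccccc2)c2ccccc2)c1 | intermediate
7 | 3-{2-[4-(5-iodo-2-methoxyphenoxy)phenyl]ethenyl}phenol (E/Z mixture, geometry not specified) | COc1ccc(I)cc1Oc1ccc(C=Cc2cccc(O)c2)cc1 | intermediate
8 | 3-{2-[4-(5-iodo-2-methoxyphenoxy)phenyl]ethyl}phenol | COc1ccc(I)cc1Oc1ccc(CCc2cccc(O)c2)cc1 | intermediate
9 | 2-fluoro-5-methoxybenzaldehyde | COc1ccc(F)c(C=O)c1 | starting material
10 | 2-(3-{2-[4-(5-iodo-2-methoxyphenoxy)phenyl]ethyl}phenoxy)-5-methoxybenzaldehyde | COc1ccc(I)cc1Oc1ccc(CCc2cccc(Oc3ccc(OC)cc3C=O)c2)cc1 | intermediate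
11 | 2-ethenyl-1-(3-{2-[4-(5-iodo-2-methoxyphenoxy)phenyl]ethyl}phenoxy)-4-methoxybenzene | C=Cc1cc(OC)ccc1Oc1cccc(c1)CCc1ccc(cc1)Oc1cc(I)ccc1OC | intermediate
12 | macrocyclic E-stilbene dimethyl ether | COc1ccc2c(c1)/C=C/c1ccc(OC)c(c1)Oc1ccc(cc1)CCc1cccc(c1)O2 | intermediate
13 | dihydroptychantol A dimethyl ether | COc1ccc2c(c1)CCc1ccc(OC)c(c1)Oc1ccc(cc1)CCc1cccc(c1)O2 | intermediate
14 | bis(dibromoboryl) ether of dihydroptychantol A (not isolated) | BrB(Br)Oc1ccc2c(c1)CCc1ccc(OB(Br)Br)c(c1)Oc1ccc(cc1)CCc1cccc(c1)O2 | intermediate
15 | dihydroptychantol A | Oc1ccc2c(c1)CCc1ccc(O)c(c1)Oc1ccc(cc1)CCc1cccc(c1)O2 | target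

**Step count**

Total steps: 9. Longest linear sequence: 8 steps (steps 1 and 3 to 9 from compound 1; step 2 lies on the side branch from compound 4).

**Steps most likely to fail**

Step 7. Intermolecular Heck coupling may outpace ring closure and give oligomers, or the iodide may be lost reductively before the alkene is engaged. The fallback sets out from styrene 11. Hydroboration with 9-borabicyclo[3.3.1]nonane (THF, rt) places boron on the terminal carbon and gives 9-{2-[2-(3-{2-[4-(5-iodo-2-methoxyphenoxy)phenyl]ethyl}phenoxy)-5-methoxyphenyl]ethyl}-9-borabicyclo[3.3.1]nonane F1. This is added slowly to PdCl2(dppf), AsPh3 and Cs2CO3 in DMF/THF/H2O at high dilution. The intramolecular B-alkyl Suzuki–Miyaura coupling with the ring B iodide forms the same ring B carbon to bridge carbon bond and the same 18-membered ring, at the saturated oxidation level. The route is rejoined at compound 13, and step 8 is not needed.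

Step 5. The methoxy group para to fluorine deactivates the ring, so substitution may be sluggish and the aldehyde may degrade under base at the temperature required. The fallback sets out from phenol 8 and uses a Chan–Lam coupling with (2-formyl-4-methoxyphenyl)boronic acid (COc1ccc(B(O)O)c(C=O)c1), Cu(OAc)2, pyridine and 4 Å molecular sieves in CH2Cl2 under air at room temperature. This copper-mediated oxidative coupling forms the same C–O bond at a temperature at which the aryl iodide does not react. It returns to the route at aldehyde 10, and no compound outside the list is made (F0).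

Step 3. Olefination may be incomplete because the doubly deprotonated salt dissolves poorly or the ylide is quenched by proton transfer. The fallback sets out from aldehyde 3 and reverses the roles of the partners, with the phenol protected.
- Reduction with NaBH4 (MeOH, 0 °C) gives [4-(5-iodo-2-methoxyphenoxy)phenyl]methanol F2.
- PPh3·HBr in refluxing MeCN converts it into {[4-(5-iodo-2-methoxyphenoxy)phenyl]methyl}triphenylphosphonium bromide F3.
- Wittig olefination (KOtBu, THF) with commercial 3-(tert-butyldimethylsilyloxy)benzaldehyde gives tert-butyl(3-{2-[4-(5-iodo-2-methoxyphenoxy)phenyl]ethenyl}phenoxy)dimethylsilane F4 as an E/Z mixture.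
- Bu4NF in THF removes the silyl group and returns to the route at stilbene phenol 7.

**Further compounds**

F1 | step 7 | 9-{2-[2-(3-{2-[4-(5-iodo-2-methoxyphenoxy)phenyl]ethyl}phenoxy)-5-methoxyphenyl]ethyl}-9-borabicyclo[3.3.1]nonane | COc1ccc(I)cc1Oc1ccc(CCc2cccc(Oc3ccc(OC)cc3CCB3C4CCCC3CCC4)c2)cc1
F0 | step 5 | none | none
F2 | step 3 | [4-(5-iodo-2-methoxyphenoxy)phenyl]methanol | COc1ccc(I)cc1Oc1ccc(CO)cc1
F3 | step 3 | {[4-(5-iodo-2-methoxyphenoxy)phenyl]methyl}triphenylphosphonium bromide | COc1ccc(I)cc1Oc1ccc(C[P+](c2ccccc2)(c2ccccc2)c2ccccc2)cc1.[Br-]
F4 | step 3 | tert-butyl(3-{2-[4-(5-iodo-2-methoxyphenoxy)phenyl]ethenyl}phenoxy)dimethylsilane (E/Z mixture) | COc1ccc(I)cc1Oc1ccc(C=Cc2cccc(O[Si](C)(C)C(C)(C)C)c2)cc1
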